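**Retrosynthetic overview**
1. Ring A (the enamine) is rebuilt last. C3 of the target is the carboxyl carbon of a cis-lactone acid (ring E, from L-glutamic acid). It is placed on C2 of the lactam-derived enamine, and the old lactam carbon is then excised, forming N4–C3 and C2=C3.
2. Rings C/D: C10–C11 comes from Claisen acylation of a tricyclic γ-lactone with O-acetyl-D-malic anhydride. C-ethylation, loss of the old lactone carbonyl as CO2 and acid spiroketalisation follow; the C13 methyl goes in last.
3. Ring B and the provisional lactone: C8–C9 is closed by a cathodic, samarium-mediated 7-exo ketyl–enoate cyclisation of an aldehyde–enoate made from methyl L-pyroglutamate.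
4. Ring order: A (bought as lactam) → B + provisional lactone → C + D → E (separate branch) → A re-formed as the enamine.

Assumption: Stemona numbering is used (N4; C1–C3/C9a ring A; C5–C9 ring B; C8–C11/O ring C; C11–C14/O ring D with C15 methyl; C16–C17 ethyl; C18–C21/O ring E with C22 methyl), and 9 (O-acetyl-D-malic anhydride, made from D-malic acid and AcCl) is taken as a catalogue compound.

**Step 1**
Reactants: 1 methyl (S)-5-oxopyrrolidine-2-carboxylate (methyl L-pyroglutamate); 2 4-chloro-1,1-dimethoxybutane
Product: 3 methyl (S)-1-(4,4-dimethoxybutyl)-5-oxopyrrolidine-2-carboxylate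
Conditions: NaH (0.97 equiv), NaI (0.2 equiv), DMF, 0 → 50 °C
Reagents that add atoms: none
Why: SN2 N-alkylation of the sodium lactamate with in-flask halide exchange; slightly less than one equivalent of NaH leaves no base able to enolise the ester, so the bought C9a (S) centre is kept.

**Step 2**
Reactants: 3 methyl (S)-1-(4,4-dimethoxybutyl)-5-oxopyrrolidine-2-carboxylate
Product: 5 ethyl (E)-3-[(S)-1-(4,4-dimethoxybutyl)-5-oxopyrrolidin-2-yl]acrylate, via aldehyde 4 (not isolated)
Conditions: iBu2AlH (1.1 equiv), CH2Cl2, −78 °C; then Ph3P=CHCO2Et (1.5 equiv), −78 → 23 °C; aq potassium sodium tartrate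
Reagents that add atoms: ethyl (triphenylphosphoranylidene)acetate, CCOC(=O)C=P(c1ccccc1)(c1ccccc1)c1ccccc1
Why: Half-reduction of the ester (N-alkyl lactam and acetal are inert at −78 °C) followed by in-flask Wittig olefination with the stabilised ylide gives the (E)-enoate without isolating the racemisation-prone α-amino aldehyde.

**Step 3**
Reactants: 5 ethyl (E)-3-[(S)-1-(4,4-dimethoxybutyl)-5-oxopyrrolidin-2-yl]acrylate
Product: 6 ethyl (E)-3-[(S)-5-oxo-1-(4-oxobutyl)pyrrolidin-2-yl]acrylate
Conditions: 1 M HCl, THF, 23 °C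
Reagents that add atoms: water, O
Why: Acid-catalysed acetal hydrolysis; a dimethyl acetal cleaves under conditions that leave enoate, lactam and C9a untouched.

**Step 4**
Reactants: 6 ethyl (E)-3-[(S)-5-oxo-1-(4-oxobutyl)pyrrolidin-2-yl]acrylate
Product: 8 (8R,9R,9aS)-tricyclic lactone-lactam (10-demethylstemoamide), via hydroxy ester 7 (not isolated)
Conditions: SmCl3 (10 mol %), nBu4NI (0.1 M), t-BuOH (3 equiv), THF/NMP 9:1, undivided cell, Mg anode, Ni-foam cathode, 5 mA cm-2, 2.4 F mol-1, 20 °C, 6 added over 4 h (final 0.01 M)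
Reagents that add atoms: none
Why: Cathodically regenerated divalent samarium converts the aldehyde into a samarium ketyl that adds 7-exo-trig to C9 of the (E)-enoate through a chelate between ketyl oxygen and ester carbonyl (samarium ketyl–olefin coupling; the stoichiometric SmI2 ring closure and cathodic samarium turnover are both known), the C9a centre held in the rigid lactam places the new C8–C9 bond so that H9/H9a are cis and O8/C10 trans, and the C8 alkoxide then lactonises.

**Step 5**
Reactants: 8 (8R,9R,9aS)-tricyclic lactone-lactam; 9 (R)-2-acetoxysuccinic anhydride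
Product: 10 (3R)-3-acetoxy-4-oxo-4-(tricyclic lactone-lactam-10-yl)butanoic acid
Conditions: LiN(SiMe3)2 (2.2 equiv), THF, −78 °C; then 9 (1.1 equiv), −78 → −40 °C; 1 M HCl
Reagents that add atoms: none
Why: Crossed Claisen acylation in which the lactone is deprotonated in preference to the far less acidic lactam, its enolate opens the anhydride at the more electrophilic carbonyl next to the acetoxy group, and the second equivalent of base holds the product as its 1,3-dicarbonyl enolate, which shields the bought C12 (R) centre from enolisation (C10 is labile and of no consequence).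

**Step 6**
Reactants: 10 (3R)-3-acetoxy-4-oxo-4-(tricyclic lactone-lactam-10-yl)butanoic acid
Product: 11 ethyl (3R)-3-acetoxy-4-[(10S)-10-ethyl tricyclic lactone-lactam-10-yl]-4-oxobutanoate
Conditions: EtI (4 equiv), K2CO3 (2.0 equiv), DMF, 23 °C
Reagents that add atoms: iodoethane, CCI
Why: C-alkylation of the stabilised β-keto-lactone enolate with a soft iodide from the convex face anti to C9a (the carboxylate is esterified at the same time); the two equivalents of K2CO3 end as KHCO3, which is too weak to touch C12-H.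

**Step 7**
Reactants: 11 ethyl (3R)-3-acetoxy-4-[(10S)-10-ethyl tricyclic lactone-lactam-10-yl]-4-oxobutanoate
Product: 13 (8R,9R,9aS,10S,11R,12R)-spiro hydroxy-lactone lactam (13-demethyl), via hydroxy keto acid 12 (not isolated)
Conditions: 0.5 M H2SO4, 1,4-dioxane/H2O 1:1, 80 °C
Reagents that add atoms: none
Why: Classical ketonic cleavage of an α-acyl-γ-butyrolactone (hydrolysis, then loss of CO2) frees C8-OH and the C11 ketone, and acid-equilibrated spiroketalisation/lactonisation sets C10 and C11 thermodynamically, with ethyl trans to C9a on ring C and the bulkier C12 arm of ring D trans to the ethyl group, C12 itself staying as bought.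

**Step 8**
Reactants: 13 (8R,9R,9aS,10S,11R,12R)-spiro hydroxy-lactone lactam (13-demethyl)
Product: 14 (8R,9R,9aS,10S,11R,12R,13R)-spiro hydroxy-lactone lactam
Conditions: LiN(iPr)2 (2.2 equiv), THF, −78 → −40 °C; MeI (1.5 equiv), DMPU, −78 → −30 °C; aq NH4Cl
Reagents that add atoms: iodomethane, CI
Why: Fráter–Seebach-type alkylation of the β-alkoxide lactone-enolate dianion, in which MeI enters anti to the C12 alkoxide, which is also the open face on the side of the ring C oxygen, giving the 12,13-trans (13R) lactone; the lactam is not deprotonated at this stoichiometry.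

**Step 9**
Reactants: 15 (S)-5-oxotetrahydrofuran-2-carboxylic acid
Product: 16 benzyl (S)-5-oxotetrahydrofuran-2-carboxylate
Conditions: BnBr (1.05 equiv), K2CO3 (1.0 equiv), DMF, 23 °C
Reagents that add atoms: benzyl bromide, BrCc1ccccc1
Why: Carboxylate O-alkylation (SN2) that does not touch the bought C18 (S) centre.

**Step 10**
Reactants: 16 benzyl (S)-5-oxotetrahydrofuran-2-carboxylate
Product: 17 benzyl (S,E)-4-[(dimethylamino)methylidene]-5-oxotetrahydrofuran-2-carboxylate
Conditions: tBuOCH(NMe2)2 (1.5 equiv), toluene, 80 °C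
Reagents that add atoms: tert-butoxybis(dimethylamino)methane, CN(C)C(OC(C)(C)C)N(C)C
Why: Aminomethylenation with Bredereck's reagent at the only CH2 next to a carbonyl gives the push–pull enaminone under conditions too mild to epimerise C18.

**Step 11**
Reactants: 17 benzyl (S,E)-4-[(dimethylamino)methylidene]-5-oxotetrahydrofuran-2-carboxylate
Product: 18 (2S,4S)-4-methyl-5-oxotetrahydrofuran-2-carboxylic acid
Conditions: H2 (5 bar), 10% Pd/C, iPrOH, 40 °C; then 1 M HCl wash
Reagents that add atoms: none
Why: Heterogeneous hydrogenation saturates the enaminone, Me2NH is lost, and the resulting exocyclic methylene is hydrogenated from the face opposite the C18 carboxyl group, giving the cis (18S,20S) lactone while the benzyl ester is hydrogenolysed.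

**Step 12**
Reactants: 14 (8R,9R,9aS,10S,11R,12R,13R)-spiro hydroxy-lactone lactam; 18 (2S,4S)-4-methyl-5-oxotetrahydrofuran-2-carboxylic acid
Product: 21 2-acyl enamine (C3H=C2 vinylogous amide carrying the ring E carbonyl group on C2), via acid chloride 19 (not isolated), via enamine 20 (not isolated)
Conditions: 18, (COCl)2, cat. DMF, CH2Cl2, 0 → 23 °C, evaporate; separately 14, IrCl(CO)(PPh3)2 (1 mol %), (HMe2Si)2O (3 equiv), toluene, 23 °C; then 2,6-lutidine (1.5 equiv), 19 (1.05 equiv), −40 → 0 °C; aq NaHCO3
Reagents that add atoms: none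
Why: Iridium-catalysed hydrosilylation reduces only the tertiary lactam (lactones inert; the hindered C12-OH is at most transiently O-silylated and freed on work-up) to an O-silyl hemiaminal that collapses to the endocyclic enamine, and Stork acylation at its nucleophilic carbon C2 under a weak hindered base (no ketene, so C18 is retained) gives the stable vinylogous amide.

**Step 13**
Reactants: 21 2-acyl enamine
Product: 23 CNP0272443.1 (target), via amino ketone 22 (not isolated)
Conditions: benzene-1,2-diamine (1.1 equiv), AcOH (2 equiv), 4 Å molecular sieves, MeCN, 40 °C, Ar; then aq K2CO3; basic alumina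
Reagents that add atoms: none
Why: Proposed new method: a one-carbon deletion with ring transposition in which benzene-1,2-diamine first exchanges with N4 at the vinylogous-amide carbon C3 (known amine exchange of enaminones, here ring-opening), its second NH2 closes a benzimidazoline on C3, and aromatisation to benzimidazole drives retro-Mannich cleavage of C2–C3, releasing amino ketone 22, whose secondary amine condenses 5-exo on the acyl carbonyl (the new C3) to give the trisubstituted endocyclic enamine; no stereocentre is formed and C18/C20 are carried over from 18; the closest known reactions are the deformylation of 2-(hydroxymethylene) ketones by benzene-1,2-diamine and the acid-induced conversion of 3-acyl-1-alkylpyrrolidin-2-ones into 2-substituted pyrrolines.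

**Compound list**
1 | methyl (S)-5-oxopyrrolidine-2-carboxylate | COC(=O)[C@@H]1CCC(=O)N1 | starting material
2 | 4-chloro-1,1-dimethoxybutane | COC(CCCCl)OC | starting material
3 | methyl (S)-1-(4,4-dimethoxybutyl)-5-oxopyrrolidine-2-carboxylate | COC(=O)[C@@H]1CCC(=O)N1CCCC(OC)OC | intermediate
4 | (S)-1-(4,4-dimethoxybutyl)-5-oxopyrrolidine-2-carbaldehyde (not isolated) | O=C[C@@H]1CCC(=O)N1CCCC(OC)OC | intermediate
5 | ethyl (E)-3-[(S)-1-(4,4-dimethoxybutyl)-5-oxopyrrolidin-2-yl]acrylate | CCOC(=O)/C=C/[C@@H]1CCC(=O)N1CCCC(OC)OC | intermediate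
6 | ethyl (E)-3-[(S)-5-oxo-1-(4-oxobutyl)pyrrolidin-2-yl]acrylate | CCOC(=O)/C=C/[C@@H]1CCC(=O)N1CCCC=O | intermediate
7 | ethyl 2-[(8R,9R,9aS)-8-hydroxy-3-oxooctahydropyrrolo[1,2-a]azepin-9-yl]acetate (not isolated) | CCOC(=O)C[C@H]1[C@H](O)CCCN2C(=O)CC[C@@H]12 | intermediate
8 | (8R,9R,9aS)-tricyclic lactone-lactam, 10-demethylstemoamide (H8/H9 trans, H9/H9a cis) | O=C1C[C@H]2[C@@H](CCCN3C(=O)CC[C@@H]23)O1 | intermediate
9 | (R)-2-acetoxysuccinic anhydride | CC(=O)O[C@@H]1CC(=O)OC1=O | starting material
10 | (3R)-3-acetoxy-4-oxo-4-(lactone-lactam-10-yl)butanoic acid (C10 labile, epimers/enol, drawn without descriptor) | O=C1C(C(=O)[C@H](OC(C)=O)CC(=O)O)[C@H]2[C@@H](CCCN3C(=O)CC[C@@H]23)O1 | intermediate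
11 | ethyl (3R)-3-acetoxy-4-[(10S)-10-ethyl lactone-lactam-10-yl]-4-oxobutanoate (ethyl anti to C9a) | CC[C@@]1(C(=O)[C@H](OC(C)=O)CC(=O)OCC)[C@H]2[C@@H](CCCN3C(=O)CC[C@@H]23)OC1=O | intermediate
12 | open 8,12-dihydroxy-11-keto-14-acid (C10 labile, not isolated) | CCC(C(=O)[C@H](O)CC(=O)O)[C@H]1[C@H](O)CCCN2C(=O)CC[C@@H]12 | intermediate
13 | (8R,9R,9aS,10S,11R,12R)-spiro hydroxy-lactone lactam, 13-demethyl | CC[C@H]1[C@H]2[C@@H](CCCN3C(=O)CC[C@@H]23)O[C@@]12OC(=O)C[C@H]2O | intermediate
14 | (8R,9R,9aS,10S,11R,12R,13R)-spiro hydroxy-lactone lactam | CC[C@H]1[C@H]2[C@@H](CCCN3C(=O)CC[C@@H]23)O[C@@]12OC(=O)[C@H](C)[C@H]2O | intermediate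
15 | (S)-5-oxotetrahydrofuran-2-carboxylic acid | OC(=O)[C@@H]1CCC(=O)O1 | starting material
16 | benzyl (S)-5-oxotetrahydrofuran-2-carboxylate | O=C(OCc1ccccc1)[C@@H]1CCC(=O)O1 | intermediate
17 | benzyl (S,E)-4-[(dimethylamino)methylidene]-5-oxotetrahydrofuran-2-carboxylate | O=C(OCc1ccccc1)[C@@H]1C/C(=C\N(C)C)C(=O)O1 | intermediate
18 | (2S,4S)-4-methyl-5-oxotetrahydrofuran-2-carboxylic acid (cis) | OC(=O)[C@@H]1C[C@H](C)C(=O)O1 | intermediate
19 | (2S,4S)-4-methyl-5-oxotetrahydrofuran-2-carbonyl chloride (not isolated) | ClC(=O)[C@@H]1C[C@H](C)C(=O)O1 | intermediate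
20 | endocyclic enamine from 14 (N4–C3H=C2H, not isolated) | CC[C@H]1[C@H]2[C@@H](CCCN3C=CC[C@@H]23)O[C@@]12OC(=O)[C@H](C)[C@H]2O | intermediate
21 | 2-acyl enamine (N4–C3H=C2–C(=O)–ring E) | CC[C@H]1[C@H]2[C@@H](CCCN3C=C(C(=O)[C@@H]4C[C@H](C)C(=O)O4)C[C@@H]23)O[C@@]12OC(=O)[C@H](C)[C@H]2O | intermediate
22 | azepane amino ketone (N4-H; C9a–CH2CH2–C(=O)–ring E, not isolated) | CC[C@H]1[C@H]2[C@@H](CCCN[C@H]2CCC(=O)[C@@H]3C[C@H](C)C(=O)O3)O[C@@]14OC(=O)[C@H](C)[C@H]4O | intermediate
23 | CNP0272443.1, (8R,9R,9aS,10S,11R,12R,13R,18S,20S) | CC[C@H]1[C@H]2[C@@H](CCCN3C([C@@H]4C[C@H](C)C(=O)O4)=CC[C@@H]23)O[C@@]12OC(=O)[C@H](C)[C@H]2O | target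

**Total step count:** 13. **Longest linear sequence:** 10 (steps 1–8, 12, 13).

**Steps most likely to fail**

Step 13 (the new step). The diamine may stop at the ring-opened anil or at a benzodiazepine, and C18 may epimerise through the iminium ion. The fallback sets out from 14 and comes back at 23, using known reactions only.
- Enamine 20 is generated as in step 12 and protonated with CF3CO2H.
- The iminium ion is intercepted in a vinylogous Mannich reaction by 3-methyl-2-(triisopropylsilyloxy)furan F4, made from 3-methylfuran-2(5H)-one, iPr3SiOTf and Et3N. Attack occurs on the face of C3 opposite to C9 and gives the butenolide amine F5.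
- H2 over Rh/Al2O3 saturates the butenolide anti to C3 to give the saturated lactone amine F6.
- Dehydrogenation with Hg(OAc)2 in aqueous AcOH followed by K2CO3 gives 23. The cost is that regioisomeric iminium ions must be separated.

Step 4. Closure of the seven-membered ring may lose to pinacol coupling or to plain cathodic reduction of the aldehyde or the enoate.

Step 12. The unsubstituted enamine 20 may oligomerise, or the C12-OH may be acylated. The fallback sets out from 14 and comes back at 21, using thio-activation in place of hydrosilylation.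
- Lawesson's reagent (toluene, 80 °C) thionates only the lactam, giving the thiolactam F1.
- MeI, then Et3N, gives the isolable ketene N,S-acetal F2.
- Acid chloride 19 with 2,6-lutidine acylates C2, giving the acylated ketene N,S-acetal F3.
- Acetone-deactivated Raney Ni in EtOH removes the methylthio group, giving 21.

**Further compounds**
F1 | step 12 | thiolactam of 14 (C3=S) | CC[C@H]1[C@H]2[C@@H](CCCN3C(=S)CC[C@@H]23)O[C@@]12OC(=O)[C@H](C)[C@H]2O
F2 | step 12 | ketene N,S-acetal (N4–C3(SMe)=C2H) | CC[C@H]1[C@H]2[C@@H](CCCN3C(SC)=CC[C@@H]23)O[C@@]12OC(=O)[C@H](C)[C@H]2O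
F3 | step 12 | 2-acyl ketene N,S-acetal | CC[C@H]1[C@H]2[C@@H](CCCN3C(SC)=C(C(=O)[C@@H]4C[C@H](C)C(=O)O4)C[C@@H]23)O[C@@]12OC(=O)[C@H](C)[C@H]2O
F4 | step 13 | 3-methyl-2-(triisopropylsilyloxy)furan | CC1=C(O[Si](C(C)C)(C(C)C)C(C)C)OC=C1
F5 | step 13 | (3S,18S)-butenolide amine | CC[C@H]1[C@H]2[C@@H](CCCN3[C@H]([C@@H]4C=C(C)C(=O)O4)CC[C@@H]23)O[C@@]12OC(=O)[C@H](C)[C@H]2O
F6 | step 13 | (3S,18S,20S)-saturated lactone amine | CC[C@H]1[C@H]2[C@@H](CCCN3[C@H]([C@@H]4C[C@H](C)C(=O)O4)CC[C@@H]23)O[C@@]12OC(=O)[C@H](C)[C@H]2O
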